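**Plan**

Rings are lettered A–D from the 2,4,6-trihydroxyphenoxy end; in rings B and C, C4 is the ether carbon flanked by the C3 and C5 hydroxyls and C1 the ether carbon para to it.
Retrosynthesis: the six methyl ethers on rings A and D are removed last; before that, ring B is cut at B3–B4 and ring C at C3–C4, which unfolds each ring into a 2-pyranone.
Enabling feature: in rings B and C the oxygens on C1, C3 and C5 sit on alternate carbons and C4 bears a fourth, so each ring is a 6-oxy-3,5-dioxohexanoate whose C1 oxygen is kept as an enol ether, i.e. a 4-oxy-2-pyranone with a CH2–O group on C6 (CH2 = future C4, lactone carbonyl = future C3).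
Further cuts: ring A oxygen to pyranone C4 (addition–elimination on a 4-bromopyranone), the CH2–O bond between the two pyranones (alkylation), and the ring-C pyranone into methyl acetoacetate plus an aryloxyacetate.
Forward: the ring-C pyranone is built (steps 3–5), triacetic acid lactone is dibrominated (steps 1–2), the halves are joined and the ring A phenol attached (steps 6–7), both lactones are folded at once into rings B and C (step 8), and BBr3 frees the phenols (step 9).
Stereochemistry: the target has no stereocentre; only the enoate geometry matters in the key step, and the pyranone rings fix it.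

Key step: step 8

Assumption: both trimethoxyphenols are bought as such. The ring A phenol is attached only after the radical bromination, because NBS would brominate a trimethoxyphenyl ring.

**Route**

Step 1
Reactants: 1 4-hydroxy-6-methyl-2H-pyran-2-one (triacetic acid lactone)
Product: 2 4-bromo-6-methyl-2H-pyran-2-one
Conditions: Bu4NBr, P2O5, toluene, 100 °C
Reagents that add atoms: tetrabutylammonium bromide, CCCC[N+](CCCC)(CCCC)CCCC.[Br-]
Why: Deoxybromination of a vinylogous acid: the 4-hydroxyl is activated as a phosphate and replaced by bromide through addition–elimination, the usual preparation of this bromopyranone.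

Step 2
Reactants: 2 4-bromo-6-methyl-2H-pyran-2-one
Product: 3 4-bromo-6-(bromomethyl)-2H-pyran-2-one
Conditions: NBS (1.0 equiv), AIBN (cat.), PhCF3, reflux
Reagents that add atoms: N-bromosuccinimide, O=C1CCC(=O)N1Br
Why: Wohl–Ziegler radical bromination should take the C6 methyl, whose radical is delocalised over the pyranone diene, while the electron-poor 4-bromo ring resists ionic bromination at C3 and no electron-rich arene is present yet.

Step 3
Reactants: 4 3,4,5-trimethoxyphenol; 5 methyl bromoacetate
Product: 6 methyl 2-(3,4,5-trimethoxyphenoxy)acetate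
Conditions: K2CO3, acetone, reflux
Reagents that add atoms: none
Why: Williamson ether synthesis, SN2 attack of the phenoxide on the activated α-bromo ester.

Step 4
Reactants: 7 methyl acetoacetate; 6 methyl 2-(3,4,5-trimethoxyphenoxy)acetate
Product: 9 methyl 3,5-dioxo-6-(3,4,5-trimethoxyphenoxy)hexanoate, via methyl acetoacetate dianion 8 (not isolated)
Conditions: 7 (2.2 equiv), NaH, THF, 0 °C; n-BuLi, 0 °C; then 6, −78 °C to 0 °C; aq. HCl
Reagents that add atoms: none
Why: Claisen acylation of the acetoacetate dianion at its terminal carbon by an ester is the standard entry to 3,5-dioxo esters; the second equivalent of dianion absorbs the acidic proton of the product, and the α-aryloxy ester is an activated acyl donor.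

Step 5
Reactants: 9 methyl 3,5-dioxo-6-(3,4,5-trimethoxyphenoxy)hexanoate
Product: 10 4-hydroxy-6-[(3,4,5-trimethoxyphenoxy)methyl]-2H-pyran-2-one
Conditions: DBU, toluene, reflux; then aq. HCl
Reagents that add atoms: none
Why: Base-promoted lactonisation of a 3,5-dioxo ester, in which the C5 enol oxygen is acylated by the ester, is the usual closure to a 4-hydroxy-2-pyranone; DBU cannot deprotonate the terminal CH2, so no carbon cyclisation competes.

Step 6
Reactants: 10 4-hydroxy-6-[(3,4,5-trimethoxyphenoxy)methyl]-2H-pyran-2-one; 3 4-bromo-6-(bromomethyl)-2H-pyran-2-one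
Product: 11 4-bromo-6-[({2-oxo-6-[(3,4,5-trimethoxyphenoxy)methyl]-2H-pyran-4-yl}oxy)methyl]-2H-pyran-2-one
Conditions: K2CO3, DMF, 0 °C to rt
Reagents that add atoms: none
Why: SN2 O-alkylation of the potassium 4-olate by the activated primary bromide in a polar aprotic solvent, as in routine preparations of 4-alkoxy-2-pyranones; the weakly basic olate should add only reversibly to the vinylic C–Br carbon.

Step 7
Reactants: 11 4-bromo-6-[({2-oxo-6-[(3,4,5-trimethoxyphenoxy)methyl]-2H-pyran-4-yl}oxy)methyl]-2H-pyran-2-one; 12 2,4,6-trimethoxyphenol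
Product: 13 4-(2,4,6-trimethoxyphenoxy)-6-[({2-oxo-6-[(3,4,5-trimethoxyphenoxy)methyl]-2H-pyran-4-yl}oxy)methyl]-2H-pyran-2-one
Conditions: K2CO3, DMF, rt
Reagents that add atoms: none
Why: Vinylogous acyl substitution (addition–elimination) of the C4 bromide by a phenoxide is known for 4-bromo-2-pyranones; bromide leaves far more readily than the alkoxide on C4 of the other pyranone, so only the brominated ring should react.

Step 8
Reactants: 13 4-(2,4,6-trimethoxyphenoxy)-6-[({2-oxo-6-[(3,4,5-trimethoxyphenoxy)methyl]-2H-pyran-4-yl}oxy)methyl]-2H-pyran-2-one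
Product: 15 5-[2,6-dihydroxy-4-(2,4,6-trimethoxyphenoxy)phenoxy]-2-(3,4,5-trimethoxyphenoxy)benzene-1,3-diol, via ring-opened bis(enoate) diester 14 (not isolated)
Conditions: Mg(OMe)2 (excess), MeOH, reflux, argon; then aq. HCl
Reagents that add atoms: none
Why: Proposed new method: magnesium-bound methoxide should add to each lactone carbonyl and open it to the (2E)-3-oxy-5-oxohex-2-enoate of 14, whose ester is held cis to the keto chain by the former ring, after which the enolate at the oxygen-bearing terminal CH2 of each ketone attacks that ester, methoxide leaves and the cyclohexenedione enolises to the aromatic diol, forming B3–B4 and C3–C4. The closest known reactions are the Mg(OMe)2- or KOH-induced recyclisation of 4-oxygenated 2-pyranones carrying a ketone side chain to phloroglucinol and resorcinol derivatives and the Claisen closure of 5-oxohexanoates to cyclohexane-1,3-diones; not yet shown are an aryloxymethyl or pyranyloxymethyl ketone carbon as the nucleophile and two such closures in one molecule. Ring B and ring C each close in the 6-(enolendo)-exo-trig mode. No stereocentre is formed. The step needs carbon acylation to be faster than methoxide exchange at C4 of either pyranone (which would strip the ring A phenoxide or cut the CH2–O link), and it needs the terminal CH2 enolate although the methylene between enol ether and ketone is more acidic; that more acidic enolate can close no ring and is only a resting state, magnesium chelation steers methoxide to the carbonyl carbon, and each closure ends in an aromatic magnesium phenoxide and cannot revert. Argon is required because the resorcinol anions formed are oxidised by air.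

Step 9
Reactants: 15 5-[2,6-dihydroxy-4-(2,4,6-trimethoxyphenoxy)phenoxy]-2-(3,4,5-trimethoxyphenoxy)benzene-1,3-diol
Product: 16 5-[2,6-dihydroxy-4-(2,4,6-trihydroxyphenoxy)phenoxy]-2-(3,4,5-trihydroxyphenoxy)benzene-1,3-diol
Conditions: BBr3 (excess), CH2Cl2, −78 °C to rt; then H2O
Reagents that add atoms: none
Why: Lewis-acid ether cleavage with BBr3 (bromide attacks the methyl group of the boron-complexed aryl methyl ether) should remove all six methyl groups, while the three diaryl ether bonds offer no sp3 carbon to bromide and should survive.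

**Compound list**

1 | 4-hydroxy-6-methyl-2H-pyran-2-one | CC1=CC(O)=CC(=O)O1 | starting material
2 | 4-bromo-6-methyl-2H-pyran-2-one | CC1=CC(Br)=CC(=O)O1 | intermediate
3 | 4-bromo-6-(bromomethyl)-2H-pyran-2-one | BrCC1=CC(Br)=CC(=O)O1 | intermediate
4 | 3,4,5-trimethoxyphenol | COc1cc(O)cc(OC)c1OC | starting material
5 | methyl bromoacetate | COC(=O)CBr | starting material
6 | methyl 2-(3,4,5-trimethoxyphenoxy)acetate | COC(=O)COc1cc(OC)c(OC)c(OC)c1 | intermediate
7 | methyl acetoacetate | COC(=O)CC(C)=O | starting material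
8 | methyl acetoacetate dianion, sodium lithium salt (formed in the flask) | [Na+].[Li+].[CH2-]C(=O)[CH-]C(=O)OC | intermediate
9 | methyl 3,5-dioxo-6-(3,4,5-trimethoxyphenoxy)hexanoate | COC(=O)CC(=O)CC(=O)COc1cc(OC)c(OC)c(OC)c1 | intermediate
10 | 4-hydroxy-6-[(3,4,5-trimethoxyphenoxy)methyl]-2H-pyran-2-one | O=C1C=C(O)C=C(COc2cc(OC)c(OC)c(OC)c2)O1 | intermediate
11 | 4-bromo-6-[({2-oxo-6-[(3,4,5-trimethoxyphenoxy)methyl]-2H-pyran-4-yl}oxy)methyl]-2H-pyran-2-one | O=C1C=C(Br)C=C(COC2=CC(=O)OC(COc3cc(OC)c(OC)c(OC)c3)=C2)O1 | intermediate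
12 | 2,4,6-trimethoxyphenol | COc1cc(OC)c(O)c(OC)c1 | starting material
13 | 4-(2,4,6-trimethoxyphenoxy)-6-[({2-oxo-6-[(3,4,5-trimethoxyphenoxy)methyl]-2H-pyran-4-yl}oxy)methyl]-2H-pyran-2-one (bis-pyranone) | O=C1C=C(Oc2c(OC)cc(OC)cc2OC)C=C(COC3=CC(=O)OC(COc4cc(OC)c(OC)c(OC)c4)=C3)O1 | intermediate
14 | methyl (2E)-6-{[(2E)-1-methoxy-1,5-dioxo-6-(3,4,5-trimethoxyphenoxy)hex-2-en-3-yl]oxy}-5-oxo-3-(2,4,6-trimethoxyphenoxy)hex-2-enoate (formed in the flask) | COC(=O)/C=C(\CC(=O)COC(=C/C(=O)OC)/CC(=O)COc1cc(OC)c(OC)c(OC)c1)Oc1c(OC)cc(OC)cc1OC | intermediate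
15 | 5-[2,6-dihydroxy-4-(2,4,6-trimethoxyphenoxy)phenoxy]-2-(3,4,5-trimethoxyphenoxy)benzene-1,3-diol | COc1cc(OC)c(Oc2cc(O)c(Oc3cc(O)c(Oc4cc(OC)c(OC)c(OC)c4)c(O)c3)c(O)c2)c(OC)c1 | intermediate
16 | 5-[2,6-dihydroxy-4-(2,4,6-trihydroxyphenoxy)phenoxy]-2-(3,4,5-trihydroxyphenoxy)benzene-1,3-diol (CNP0333502.0) | Oc1cc(O)c(Oc2cc(O)c(Oc3cc(O)c(Oc4cc(O)c(O)c(O)c4)c(O)c3)c(O)c2)c(O)c1 | target

**Step count and risks**

Total steps: 9. Longest linear sequence: 7 steps (steps 3–9, from 4 to 16); steps 1–2 form the second branch and join at step 6.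

Steps most likely to fail:

1. Step 8 (Proposed new method). Methoxide exchange at the vinylogous ester carbons may strip the ring A phenoxide or cut the CH2–O link before either carbon cyclisation occurs. Once ring B has closed, its phenoxides may shift the still intact second pyranone to a neighbouring oxygen, or only one of the two rings may close. Fallback (iterative Ullmann ether synthesis, known chemistry), setting out from 12: 4-bromo-2,6-dimethoxyphenol is benzylated (BnBr, K2CO3, DMF) to 2-(benzyloxy)-5-bromo-1,3-dimethoxybenzene F1. Ullmann coupling of 12 with F1 (CuI, N,N-dimethylglycine, Cs2CO3, dioxane, 100 °C) should give 2-[4-(benzyloxy)-3,5-dimethoxyphenoxy]-1,3,5-trimethoxybenzene F2, and hydrogenolysis (H2, Pd/C, EtOAc) the phenol 2,6-dimethoxy-4-(2,4,6-trimethoxyphenoxy)phenol F3. A second coupling with F1 should give 2-{4-[4-(benzyloxy)-3,5-dimethoxyphenoxy]-3,5-dimethoxyphenoxy}-1,3,5-trimethoxybenzene F4, and hydrogenolysis 4-[2,6-dimethoxy-4-(2,4,6-trimethoxyphenoxy)phenoxy]-2,6-dimethoxyphenol F5. A third coupling, with 5-bromo-1,2,3-trimethoxybenzene, should give the decamethyl ether 5-[2,6-dimethoxy-4-(2,4,6-trimethoxyphenoxy)phenoxy]-1,3-dimethoxy-2-(3,4,5-trimethoxyphenoxy)benzene F6. BBr3 under the conditions of step 9 then cleaves all ten methyl ethers and the fallback returns to the route at 16.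

2. Step 6. The ambident pyranone anion may be alkylated at C3 or at the lactone oxygen instead of the 4-oxygen, and the bis-electrophile may be consumed at its vinylic bromide. Fallback (Mitsunobu etherification, which alkylates 4-hydroxy-2-pyranones on the 4-oxygen under neutral conditions), setting out from 3: HCO2Na in DMF should displace only the primary bromide to give (4-bromo-2-oxo-2H-pyran-6-yl)methyl formate F7. Dilute HCl in aqueous THF cleaves the formate to 4-bromo-6-(hydroxymethyl)-2H-pyran-2-one F8. Coupling of F8 with 10 (PPh3, DIAD, THF, 0 °C to rt, the reagents premixed) returns to the route at 11.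

3. Step 9. Cleavage of the six methyl ethers may stop short as boron phenoxides accumulate, and the free decaphenol may be lost by air oxidation and on chromatography. Fallback (isolation through a stable derivative), setting out from 15: after the BBr3 treatment the crude polyphenol is not isolated but acetylated (Ac2O, pyridine) to the decaacetate 5-[2,6-diacetoxy-4-(2,4,6-triacetoxyphenoxy)phenoxy]-2-(3,4,5-triacetoxyphenoxy)benzene-1,3-diyl diacetate F9. F9 can be purified on silica and separated from under-demethylated material. Acid-catalysed methanolysis (HCl from AcCl in degassed MeOH, argon) then removes the acetates and returns to the route at 16.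

**Further compounds**

F1 | step 8 | 2-(benzyloxy)-5-bromo-1,3-dimethoxybenzene | COc1cc(Br)cc(OC)c1OCc1ccccc1
F2 | step 8 | 2-[4-(benzyloxy)-3,5-dimethoxyphenoxy]-1,3,5-trimethoxybenzene | COc1cc(OC)c(Oc2cc(OC)c(OCc3ccccc3)c(OC)c2)c(OC)c1
F3 | step 8 | 2,6-dimethoxy-4-(2,4,6-trimethoxyphenoxy)phenol | COc1cc(OC)c(Oc2cc(OC)c(O)c(OC)c2)c(OC)c1
F4 | step 8 | 2-{4-[4-(benzyloxy)-3,5-dimethoxyphenoxy]-3,5-dimethoxyphenoxy}-1,3,5-trimethoxybenzene | COc1cc(OC)c(Oc2cc(OC)c(Oc3cc(OC)c(OCc4ccccc4)c(OC)c3)c(OC)c2)c(OC)c1
F5 | step 8 | 4-[2,6-dimethoxy-4-(2,4,6-trimethoxyphenoxy)phenoxy]-2,6-dimethoxyphenol | COc1cc(OC)c(Oc2cc(OC)c(Oc3cc(OC)c(O)c(OC)c3)c(OC)c2)c(OC)c1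
F6 | step 8 | 5-[2,6-dimethoxy-4-(2,4,6-trimethoxyphenoxy)phenoxy]-1,3-dimethoxy-2-(3,4,5-trimethoxyphenoxy)benzene | COc1cc(OC)c(Oc2cc(OC)c(Oc3cc(OC)c(Oc4cc(OC)c(OC)c(OC)c4)c(OC)c3)c(OC)c2)c(OC)c1
F7 | step 6 | (4-bromo-2-oxo-2H-pyran-6-yl)methyl formate | O=COCC1=CC(Br)=CC(=O)O1
F8 | step 6 | 4-bromo-6-(hydroxymethyl)-2H-pyran-2-one | OCC1=CC(Br)=CC(=O)O1
F9 | step 9 | 5-[2,6-diacetoxy-4-(2,4,6-triacetoxyphenoxy)phenoxy]-2-(3,4,5-triacetoxyphenoxy)benzene-1,3-diyl diacetate | CC(=O)Oc1cc(OC(C)=O)c(Oc2cc(OC(C)=O)c(Oc3cc(OC(C)=O)c(Oc4cc(OC(C)=O)c(OC(C)=O)c(OC(C)=O)c4)c(OC(C)=O)c3)c(OC(C)=O)c2)c(OC(C)=O)c1
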